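(All constants were set for the occasion; the rest is arithmetic.)

In a stirred vessel of constant volume, the starting material and the partner each open into a reactive form, and those forms then meet, in the flasks below.

    starting material → open intermediate (k1 = 0.19 s⁻¹)
    partner → second intermediate (k2 = 0.71 s⁻¹)
    open intermediate + second intermediate → target (k3 = 2.6 L mol⁻¹ s⁻¹)
    2 open intermediate → homo product (k4 = 2.4 L mol⁻¹ s⁻¹)
    partner → decomposition product (k5 = 4.4 × 10⁻⁴ s⁻¹)
    starting material + second intermediate → side product (k6 = 7.8 L mol⁻¹ s⁻¹)
    starting material + protic impurity → quenched substrate (k7 = 1.6 L mol⁻¹ s⁻¹)

| flask | starting material | partner | protic impurity | time | remark |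
|---|---|---|---|---|---|
| Monday's | 20 mM (fed, over 12 s) | 0.950 equiv | 20.0 mM | 20 s | all else is in the flask from the start; the feed brings no volume worth counting |
| Friday's | 20 mM | 0.950 equiv (fed, over 12 s) | 20.0 mM | 20 s | all else is in the flask from the start; the feed brings no volume worth counting |
| Thursday's | 20 mM | 0.950 equiv | 20.0 mM | 20 s | everything together at the start |
| Tuesday's | 20 mM (in portions, 5, over 12 s) | 0.950 equiv | 20.0 mM | 20 s | first portion at the start, last at 12 s |
| Wednesday's | 20 mM (fed, over 1.2 s) | 0.950 equiv | 20.0 mM | 20 s | all else is in the flask from the start; the feed brings no volume worth counting |

- in percentages every species weighs as the starting material in it: one homo product counts as two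
- where a step has two of a species, its rate is k times that concentration squared, and two are used at each turn
- run time (Monday's): 20 s

* the flask that comes out highest in share of target in target plus homo product, or "all alike" when all lie within 1.5 percentage points (Monday's / Friday's / Thursday's / Tuesday's / Wednesday's / all alike)
* share of target in target plus homo product at the end, Monday's
* share of target in target plus homo product at the end, Friday's
* share of target in target plus homo product at the end, Thursday's
* share of target in target plus homo product at the end, Tuesday's
* share of target in target plus homo product at the end, Wednesday's

Write the balance of the partner, the smaller charge at 0.950 equiv: what has opened is either still standing as second intermediate or has left as target or side product. Open intermediate meets that standing pool, while two of its own kind go at each homo turn. Counted as starting material, homo product therefore grows against target as twice the homo constant times open intermediate against the target constant times second intermediate. Carry 1.85: this parity ratio is the second intermediate per open intermediate at which target and homo product grow equally, a selectivity factor.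

Which numbers must you know well in Thursday's? The decomposition constant need not be exact, since at 4.4 × 10⁻⁴ s⁻¹ against 0.71 s⁻¹ decomposition takes hardly any of the partner. In Thursday's the partner's half-life by opening is 0.976 s, shorter than the 3.6 s half-life of starting material by step 1 alone. The impurity's drain, 0.0320 s⁻¹, is smaller than the opening at 0.19 s⁻¹. The target and homo constants enter in full through the parity ratio, and the side constant enters through the balance.

Now my number for Thursday's. I guess second intermediate at 9.50 mM, half the partner charge. Starting material then opens to the extent of 64.2 %, so 12.8 mM passes through open intermediate. I let 6.42 mM of that stand, half of it, since its exit at 0.0555 s⁻¹ gives a lifetime near the run. The share comes to 44.5 %, and my reckoning stops there, before the dosed flasks.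

The forecast gives 54 % for Monday's, 39 % for Friday's, 48 % for Thursday's, 53 % for Tuesday's and 48 % for Wednesday's, and it names Monday's highest. Its ground is that “keeping the open intermediate low against a standing pool of second intermediate favours target”. For Thursday's my figure lies below its value.

The flasks give 53.8 % for Monday's, 37.4 % for Friday's, 48.3 % for Thursday's, 55.4 % for Tuesday's and 48.5 % for Wednesday's, so Tuesday's stands highest, 1.6 percentage points above Monday's. Thursday's ends with 9.76 mM of second intermediate against 4.59 mM of open intermediate, a ratio of 2.12, above the parity ratio of 1.85. Friday's ends with 13.1 mM against 5.33 mM, a ratio of 2.46, also above it, and at 200 s Friday's share reads 49.5 %.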